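Assumption: the target has no stereocentre and no stereogenic double bond, so it is achiral and "single enantiomer" places no demand on the route.

## Structural features

Isochandalone is an isoflavone: a benzopyran-4-one (rings A and C) whose C3 carries an aryl group that is itself the benzo ring (ring B) of a 2,2-dimethyl-2H-chromene, joined through chromene C6 so that the pyran oxygen is para to the C3–aryl bond. Ring A has a phloroglucinol oxygen pattern: O1 on C8a, a hydroxyl on C5 that is hydrogen-bonded to the C4 carbonyl, a hydroxyl on C7, a prenyl chain on C6 between them, and hydrogen on C8. All selectivity problems are therefore regiochemical. The fragile groups are the prenyl olefin flanked by two phenols (acid closes it to a chroman; hydrogenation and electrophiles destroy it), the electron-rich styrene-type olefin of the chromene, and C2 of the pyranone, which nucleophiles attack with ring opening. The real difficulty is to place three things without ambiguity: prenyl on C6 and not C8, the aryl group on C3 and not C2, and the right one of the three phloroglucinol oxygens in the pyranone. The key step exploits the fact that O1 and the C4 carbonyl sit on the adjacent ring-A carbons C8a and C4a. Ring C is therefore a salicylaldehyde (O1–C8a–C4a–C4) plus a two-carbon unit C2=C3 that can arrive as an alkyne with ring B already attached. The phenol behind that salicylaldehyde has a mirror plane through its oxygen and the prenyl-bearing carbon, so formylation at either ortho position gives the same aldehyde.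

## Logic of the disconnections

17 to 16. The last bonds cut are the two acetal O–CH2 bonds on O5 and O7. The phenols stay masked to the end because a free O5–H or O7–H would be a further candidate for O1 in the ring-forming step. Acetals are chosen because the same groups direct the lithiation at the start. No skeletal simplification results. The forward step must use acid that stops short of adding a phenol to the C6 side-chain olefin or hydrating the pyran olefin of ring B.

16 to 15. The C2–H bond is exchanged for a C2–Si bond. Silicon is there only to decide which alkyne carbon becomes C2. Its removal costs one step and no skeletal bond. The forward step must cleave C–Si without letting a nucleophile open the pyranone at C2.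

15 to 8 + 14. The cuts are C3–C4 and O1–C2, the two bonds that tie the C2=C3 unit into ring C. The molecule falls into two fragments of nearly equal size, each holding its own regiochemical information: 8 has the complete ring A pattern with a single free phenol, and 14 has the finished ring B with the future C2–C3 unit. Ring C and both bonds are made in one operation and the core needs no later adjustment. The forward step must cleave the aldehyde C–H, insert the alkyne in one orientation, and leave two olefins and two acetals alone.

14 to 12 + 13. The aryl–alkynyl C(sp2)–C(sp) bond is cut, the natural junction between a silylated two-carbon unit and an aryl halide. This leaves 12, a simple bicyclic bromide. The coupling must work on an electron-rich aryl bromide without loss of the alkynyl silicon.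

12 to 11, then 9 + 10. The pyran of ring B is opened at the bond between the aromatic ortho carbon and the ring CH (C4a–C4), which gives the propargyl ether 11. The ether O–CMe2 bond of 11 is then cut. 9 is para-substituted with two equivalent ortho positions, so the pyran can close in only one way. The forward cascade needs strong heat, which at this early stage no sensitive group has to survive.

8 to 7. The aryl–CHO bond is cut. Because the two ortho positions of 7 are equivalent, formylation can give only one salicylaldehyde. The phenol that directs formylation is the oxygen that becomes O1, and the prenyl group is para to it, which is the future C6. This removes the C6/C8 question from the synthesis. The forward step must be ortho-specific and non-acidic.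

7 to 6, then 3 + 4 by way of 5. The O–Si bond is cut, then the aryl–CH2 bond. The carbon between the two acetal oxygens of 3 is its most acidic ring position, so the side chain is attached where the two directing groups converge. A free third hydroxyl cannot be carried through the lithiation, so that oxygen carries a bulky silyl group that neither directs metalation nor offers an acidic proton. The forward step needs lithiation at one site and substitution at the primary carbon of 4.

3 to 2 to 1. The two acetal O–C bonds and the O–Si bond are cut, which leads to the symmetric triol 1. The only demand is that silylation stops at one oxygen, which stoichiometry controls.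

## Other disconnections considered

Alternative 1: The cut removes C3 and its aryl group from ring C (bonds C2–C3 and C3–C4). This leaves a 3-siloxybenzofuran A2, whose furan C2=C3 bond supplies chromone C2 and C4, and an aryl chlorodiazirine A3, which supplies C3 with ring B attached. In the forward key step A3 loses nitrogen, the carbene centre so generated cyclopropanates the enol-ether double bond of A2, and chloride loss with O–Si cleavage opens the cyclopropane to the pyranone. The product is the 6-allyl isoflavone A1; an allyl-to-prenyl cross-metathesis and acetal removal would follow.
- In its favour: the aryl group sits on the inserted carbon and can only become C3. The C2/C3 question that the chosen plan answers with a silyl preference does not arise, and on this point the alternative is the better plan. The step also needs no metal, no oxidant and little heat.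
- Against it here: a free carbene is generated beside other electron-rich olefins. The pyran olefin of ring B is present in A3 and in A1, and a prenyl group would be a third trap, which is why A1 carries an allyl stand-in and needs a metathesis step. The synthesis of A3 involves a hypochlorite oxidation that the chromene olefin may not tolerate. The ring-A precursor of A2 faces the C-alkylation regiochemistry that the chosen plan removes by symmetry.
- Comparison: both key steps extrapolate a known ring-forming reaction to a new partner, so neither is safer in principle. The alternative is superior in certainty of aryl placement. The chosen plan is superior in chemoselectivity (an alkyne-selective metal insertion against an indiscriminate carbene), in convergence (8 and 14 are of equal size) and in length, because the carbene route adds the diazirine synthesis and the allyl-to-prenyl exchange.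

Alternative 2: The cut is the O–CMe2 bond of the ring B pyran together with its ring double bond. It leads back to the diprenyl isoflavone A5, which has an open prenyl group ortho to the free 4'-phenol. In the forward key step DDQ abstracts hydride from the benzylic CH2 and the oxidised intermediate closes by oxa-6π electrocyclisation to A4, one acetal away from 17.
- In its favour: the step is biomimetic, metal-free and runs near room temperature, and the sequence is well established for simple ortho-prenylphenols. Only one deprotection follows the key step, against two operations in the chosen plan, so the alternative has the better endgame.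
- Against it here: A5 contains a second ortho-prenylphenol unit in ring A (5-OH beside the C6 prenyl). Chelation of that hydroxyl to the C4 carbonyl should slow its oxidation, but the discrimination rests on a rate difference and not on structure. The key step forms one C–O bond and none of the isoflavone core, so ring C and the C3–aryl bond must still be made by another strategy, with two prenyl groups to place and three phenols to differentiate.
- Comparison: the mechanism of this key step is better understood than a silyl-directed insertion, and on that point the alternative is the better. The pyran closure is equally unambiguous in both plans (a single ortho phenol there, the symmetric 9 here). The alternative postpones the core construction, so it should be longer and more linear, and it exposes a late intermediate to a strong oxidant, whereas the chosen plan builds the pyran in step 7 on a simple ether.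

Alternative 3: The cut is the bond between ring B and the pyran CH (C3'–CH), with the O–CMe2 bond kept. It leads back to A7, the aryl 1,1-dimethylpropargyl ether of the otherwise complete, acetal-protected isoflavone. In the forward key step heating triggers an aromatic propargyl Claisen rearrangement, tautomerisation, a 1,5-hydrogen shift and an oxa-6π closure to give A6, which is the same compound as 16.
- In its favour: the cascade is reliable and its regiochemistry is automatic, because the two positions ortho to the 4'-oxygen are equivalent. The isoflavone core would come from conventional chemistry in which the aryl position is never in doubt, which is better than the chosen plan on that point. No silicon has to be removed, so A6 is reached without a desilylation step.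
- Against it here: the cascade needs 150–190 °C and is applied to the most advanced intermediate, which carries the C6 prenyl group and two acetals. The free 4'-phenol needed for propargylation is a fourth oxygen to differentiate. As in alternative 2, the key step builds neither ring C nor the C3–aryl bond, so the route is linear and longer.
- Comparison: the chosen plan uses the identical pericyclic cascade (step 7) at the cheapest point, on 11, where nothing else can suffer from heat, and then joins the finished ring B to ring A in the ring-C-forming step. The two plans are equal in pyran-forming chemistry and reach the same penultimate compound. The alternative is safer in isoflavone regiochemistry; the chosen plan is shorter and more convergent.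

Key step: step 9

## Route

Step 1
Reactants: 1 phloroglucinol (benzene-1,3,5-triol)
Product: 2 5-{[tri(propan-2-yl)silyl]oxy}benzene-1,3-diol
Conditions: TIPSCl (1.0 equiv), 1 (3 equiv), imidazole, DMF, 0 °C to rt
Reagents that add atoms: triisopropylsilyl chloride, CC(C)[Si](Cl)(C(C)C)C(C)C
Why: Silylation of a phenol with a hindered chlorosilane and imidazole; the three hydroxyls of 1 are equivalent, so the only issue is the degree of silylation, and an excess of the cheap, water-soluble triol should hold it at one. The bulky silyl ether is chosen because it survives butyllithium, does not direct metalation and shields its own ortho positions.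

Step 2
Reactants: 2 5-{[tri(propan-2-yl)silyl]oxy}benzene-1,3-diol
Product: 3 [3,5-bis(methoxymethoxy)phenoxy]tri(propan-2-yl)silane
Conditions: MOMCl, i-Pr2NEt, CH2Cl2, 0 °C to rt
Reagents that add atoms: chloromethyl methyl ether, COCCl
Why: O-Alkylation of the two remaining phenols by the α-chloro ether under amine base gives the two acetals that serve first as metalation directors and later as the O5/O7 protecting groups; the hindered aryl silyl ether is inert to these conditions.

Step 3
Reactants: 3 [3,5-bis(methoxymethoxy)phenoxy]tri(propan-2-yl)silane; 4 prenyl bromide (1-bromo-3-methylbut-2-ene)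
Product: 6 [3,5-bis(methoxymethoxy)-4-(3-methylbut-2-en-1-yl)phenoxy]tri(propan-2-yl)silane, via aryllithium 5 (not isolated)
Conditions: n-BuLi, THF, 0 °C to rt; then 4, −78 °C to rt
Reagents that add atoms: none
Why: Directed ortho-metalation takes place at the one ring carbon flanked by two acetal oxygens, which chelate lithium cooperatively, while the positions next to the bulky silyl ether are not activated. The aryllithium then displaces bromide at the primary carbon of 4 (SN2 alkylation).

Step 4
Reactants: 6 [3,5-bis(methoxymethoxy)-4-(3-methylbut-2-en-1-yl)phenoxy]tri(propan-2-yl)silane
Product: 7 3,5-bis(methoxymethoxy)-4-(3-methylbut-2-en-1-yl)phenol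
Conditions: TBAF, AcOH, THF, 0 °C
Reagents that add atoms: none
Why: Fluoride-induced cleavage of an aryl silyl ether; buffering with acetic acid protects the electron-rich phenoxide from air oxidation, and the acetals and the olefin are not affected.

Step 5
Reactants: 7 3,5-bis(methoxymethoxy)-4-(3-methylbut-2-en-1-yl)phenol
Product: 8 6-hydroxy-2,4-bis(methoxymethoxy)-3-(3-methylbut-2-en-1-yl)benzaldehyde
Conditions: MgCl2, Et3N, (CH2O)n, MeCN, reflux
Reagents that add atoms: paraformaldehyde (formaldehyde source), C=O
Why: Magnesium-mediated ortho-formylation of a phenol: the magnesium phenoxide delivers formaldehyde only to the ortho position, and ortho-hydroxymethylation is followed by Oppenauer-type hydride transfer to a second equivalent of formaldehyde. The two ortho positions of 7 are equivalent, so a single aldehyde should form, with its only free phenol on the oxygen that becomes O1 and the prenyl group para to it; the basic medium spares the acetals.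

Step 6
Reactants: 9 4-bromophenol; 10 3-chloro-3-methylbut-1-yne
Product: 11 1-bromo-4-[(2-methylbut-3-yn-2-yl)oxy]benzene
Conditions: DBU, CuCl2·2H2O (cat.), MeCN, 0 °C to rt
Reagents that add atoms: none
Why: Copper-catalysed propargylic substitution, in which a copper acetylide of the tertiary propargylic chloride ionises and is captured by the phenoxide; this is the standard entry to aryl 1,1-dimethylpropargyl ethers and avoids a direct SN2 at a tertiary carbon.

Step 7
Reactants: 11 1-bromo-4-[(2-methylbut-3-yn-2-yl)oxy]benzene
Product: 12 6-bromo-2,2-dimethyl-2H-chromene
Conditions: PhNEt2, 190 °C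
Reagents that add atoms: none
Why: Thermal aromatic propargyl Claisen rearrangement to either of the two equivalent ortho positions, then tautomerisation, a 1,5-hydrogen shift and oxa-6π electrocyclisation close the 2,2-dimethyl-2H-pyran; the para bromine ends at C6 of the chromene.

Step 8
Reactants: 12 6-bromo-2,2-dimethyl-2H-chromene; 13 trimethylsilylacetylene (ethynyltrimethylsilane)
Product: 14 [(2,2-dimethyl-2H-chromen-6-yl)ethynyl]trimethylsilane
Conditions: Pd(PhCN)2Cl2 (cat.), [t-Bu3PH]BF4 (cat.), CuI (cat.), i-Pr2NH, 1,4-dioxane, rt to 45 °C, sealed
Reagents that add atoms: none
Why: Sonogashira coupling of an aryl bromide with a terminal alkyne; the bulky electron-rich phosphine lets the electron-rich bromide react near room temperature, where the volatile alkyne and the alkynyl C–Si bond are safe.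

Step 9
Reactants: 8 6-hydroxy-2,4-bis(methoxymethoxy)-3-(3-methylbut-2-en-1-yl)benzaldehyde; 14 [(2,2-dimethyl-2H-chromen-6-yl)ethynyl]trimethylsilane
Product: 15 3-(2,2-dimethyl-2H-chromen-6-yl)-5,7-bis(methoxymethoxy)-6-(3-methylbut-2-en-1-yl)-2-(trimethylsilyl)-4H-chromen-4-one
Conditions: [RhCl(cod)]2 (cat.), C5H2Ph4 (cat.), Cu(OAc)2·H2O (2.2 equiv), 14 (1.3 equiv), o-xylene, 130 °C, N2
Reagents that add atoms: none
Why: The phenoxide of 8 binds rhodium and delivers it to the aldehyde C–H, which is cleaved to a five-membered acyl rhodacycle (Rh–O–C8a–C4a–C4); the alkyne of 14 inserts into the Rh–acyl bond, C–O reductive elimination from the seven-membered oxarhodacycle releases 15, and copper(II) returns the metal to its active oxidation state. The closest known reaction type is the rhodium/copper oxidative [4+2] annulation of salicylaldehydes with internal alkynes to 2,3-disubstituted chromones. Ring C closes as a six-membered ring in the O1–C2 reductive elimination, with four atoms (O1, C8a, C4a, C4) from 8 and two (C2, C3) from 14; no stereocentre is formed. The step needs one insertion orientation: the trimethylsilyl group should take the rhodium-bound carbon (long Rh–C bond, α-silyl stabilisation, least clash with the migrating acyl group), as bulky silyl groups do in Larock-type annulations, which puts the chromenyl group on C3; this preference is an expectation that has not been tested with this catalyst. Which oxygen becomes O1 is not in question, because 8 has a single free phenol and the two acetal oxygens cannot bind the metal as phenoxides. The trisubstituted prenyl olefin and the cyclic cis olefin of the chromene are poorer ligands than the alkyne and should remain spectators, and the excess of 14 covers any loss of alkynyl silicon.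

Step 10
Reactants: 15 3-(2,2-dimethyl-2H-chromen-6-yl)-5,7-bis(methoxymethoxy)-6-(3-methylbut-2-en-1-yl)-2-(trimethylsilyl)-4H-chromen-4-one
Product: 16 3-(2,2-dimethyl-2H-chromen-6-yl)-5,7-bis(methoxymethoxy)-6-(3-methylbut-2-en-1-yl)-4H-chromen-4-one
Conditions: TBAF, AcOH, THF, 0 °C to rt
Reagents that add atoms: none
Why: Protodesilylation of an α-oxygenated vinylsilane: fluoride attacks silicon and the departing C2 carbanion, stabilised by the ring oxygen and the electron-poor pyranone, is protonated by acetic acid. Buffering avoids hydroxide-type attack at C2 and opening of the pyranone.

Step 11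
Reactants: 16 3-(2,2-dimethyl-2H-chromen-6-yl)-5,7-bis(methoxymethoxy)-6-(3-methylbut-2-en-1-yl)-4H-chromen-4-one
Product: 17 isochandalone, 3-(2,2-dimethyl-2H-chromen-6-yl)-5,7-dihydroxy-6-(3-methylbut-2-en-1-yl)-4H-chromen-4-one
Conditions: HCl (aq., dilute), MeOH–THF, 45 °C
Reagents that add atoms: none
Why: Acid-catalysed acetal methanolysis frees both phenols, the chelated 5-O acetal first. Dilute acid at moderate temperature is the usual compromise for prenylated phenols and should stay below the threshold for chroman formation or hydration of the chromene.

## Compound list

1 | phloroglucinol (benzene-1,3,5-triol) | Oc1cc(O)cc(O)c1 | starting material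
2 | 5-{[tri(propan-2-yl)silyl]oxy}benzene-1,3-diol | CC(C)[Si](Oc1cc(O)cc(O)c1)(C(C)C)C(C)C | intermediate
3 | [3,5-bis(methoxymethoxy)phenoxy]tri(propan-2-yl)silane | COCOc1cc(OCOC)cc(O[Si](C(C)C)(C(C)C)C(C)C)c1 | intermediate
4 | prenyl bromide (1-bromo-3-methylbut-2-ene) | CC(C)=CCBr | starting material
5 | {2,6-bis(methoxymethoxy)-4-[tri(propan-2-yl)silyloxy]phenyl}lithium | [Li]c1c(OCOC)cc(O[Si](C(C)C)(C(C)C)C(C)C)cc1OCOC | intermediate (not isolated)
6 | [3,5-bis(methoxymethoxy)-4-(3-methylbut-2-en-1-yl)phenoxy]tri(propan-2-yl)silane | COCOc1cc(O[Si](C(C)C)(C(C)C)C(C)C)cc(OCOC)c1CC=C(C)C | intermediate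
7 | 3,5-bis(methoxymethoxy)-4-(3-methylbut-2-en-1-yl)phenol | COCOc1cc(O)cc(OCOC)c1CC=C(C)C | intermediate
8 | 6-hydroxy-2,4-bis(methoxymethoxy)-3-(3-methylbut-2-en-1-yl)benzaldehyde (the 2-hydroxy-4,6-bis(methoxymethoxy)-5-prenylbenzaldehyde of aldehyde-first numbering) | COCOc1cc(O)c(C=O)c(OCOC)c1CC=C(C)C | intermediate
9 | 4-bromophenol | Oc1ccc(Br)cc1 | starting material
10 | 3-chloro-3-methylbut-1-yne | CC(C)(Cl)C#C | starting material
11 | 1-bromo-4-[(2-methylbut-3-yn-2-yl)oxy]benzene | C#CC(C)(C)Oc1ccc(Br)cc1 | intermediate
12 | 6-bromo-2,2-dimethyl-2H-chromene | CC1(C)C=Cc2cc(Br)ccc2O1 | intermediate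
13 | trimethylsilylacetylene (ethynyltrimethylsilane) | C[Si](C)(C)C#C | starting material
14 | [(2,2-dimethyl-2H-chromen-6-yl)ethynyl]trimethylsilane | C[Si](C)(C)C#Cc1ccc2c(c1)C=CC(C)(C)O2 | intermediate
15 | 3-(2,2-dimethyl-2H-chromen-6-yl)-5,7-bis(methoxymethoxy)-6-(3-methylbut-2-en-1-yl)-2-(trimethylsilyl)-4H-chromen-4-one | COCOc1cc2oc([Si](C)(C)C)c(-c3ccc4c(c3)C=CC(C)(C)O4)c(=O)c2c(OCOC)c1CC=C(C)C | intermediate
16 | 3-(2,2-dimethyl-2H-chromen-6-yl)-5,7-bis(methoxymethoxy)-6-(3-methylbut-2-en-1-yl)-4H-chromen-4-one | COCOc1cc2occ(-c3ccc4c(c3)C=CC(C)(C)O4)c(=O)c2c(OCOC)c1CC=C(C)C | intermediate
17 | isochandalone, 3-(2,2-dimethyl-2H-chromen-6-yl)-5,7-dihydroxy-6-(3-methylbut-2-en-1-yl)-4H-chromen-4-one (achiral) | CC(C)=CCc1c(O)cc2occ(-c3ccc4c(c3)C=CC(C)(C)O4)c(=O)c2c1O | target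

## Step count and least certain steps

Total steps: 11. Longest linear sequence: 8 (steps 1–5 and 9–11, from 1). The ring B branch (steps 6–8) has 3 steps before the junction.

**Step 9 (key step).** The most likely failure is insertion in the opposite orientation, with the aryl-bearing carbon on rhodium, which would lead to a 2-aryl-3-silyl (flavone-type) product. Aryl groups also favour the metal-bound position in such insertions, and the silyl preference is carried over from palladium chemistry. Lesser dangers are loss of the alkynyl silicon in hot copper acetate before insertion, decarbonylation of the hindered acyl-rhodium, and Lewis-acid loss of the acetal next to the aldehyde, which would create a second candidate for O1. A bulkier trialkylsilyl group on the alkyne would be the first adjustment.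

The fallback changes the approach to cross-coupling at C3; it sets out from 8 (and uses 12) and returns at 16, so that step 10 is not needed.
- 8 would be treated with excess methylmagnesium bromide in THF to give 2-(1-hydroxyethyl)-3,5-bis(methoxymethoxy)-4-(3-methylbut-2-en-1-yl)phenol F1 (racemic; its stereocentre disappears in the next operation).
- Oxidation with activated manganese dioxide would give 1-[6-hydroxy-2,4-bis(methoxymethoxy)-3-(3-methylbut-2-en-1-yl)phenyl]ethan-1-one F2.
- Condensation with N,N-dimethylformamide dimethyl acetal would give (2E)-3-(dimethylamino)-1-[6-hydroxy-2,4-bis(methoxymethoxy)-3-(3-methylbut-2-en-1-yl)phenyl]prop-2-en-1-one F3.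
- Iodine in the presence of pyridine would close it to 3-iodo-5,7-bis(methoxymethoxy)-6-(3-methylbut-2-en-1-yl)-4H-chromen-4-one F4.
- In parallel, Miyaura borylation of 12 (bis(pinacolato)diboron, Pd(dppf)Cl2, KOAc) would give 2-(2,2-dimethyl-2H-chromen-6-yl)-4,4,5,5-tetramethyl-1,3,2-dioxaborolane F5.
- Suzuki coupling of F4 with F5 would give 16.

**Step 3.** The most likely failure is attack of the hindered aryllithium at the tertiary end of the allylic bromide (SN2' substitution, which gives a 1,1-dimethylallyl side chain), besides incomplete metalation. The fallback sets out from 3 and returns at 6. The same aryllithium 5 would be trapped with allyl bromide, for which both substitution modes give one product, [3,5-bis(methoxymethoxy)-4-(prop-2-en-1-yl)phenoxy]tri(propan-2-yl)silane F6. Olefin cross-metathesis of F6 with 2-methylbut-2-ene and a second-generation Grubbs catalyst would then give 6.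

**Step 5.** The most likely failure is magnesium-assisted loss of the acetal that becomes chelated next to the new carbonyl, or stalling before the hydride-transfer stage on prolonged heating. The fallback sets out from 7 and returns at 8. Ortho-bromination of the very electron-rich ring with N-bromosuccinimide at −78 °C would give 2-bromo-3,5-bis(methoxymethoxy)-4-(3-methylbut-2-en-1-yl)phenol F7. Deprotonation of F7 with sodium hydride, bromine–lithium exchange with tert-butyllithium at −78 °C and quenching with DMF would give 8. The symmetry of 7 still fixes the position.

**Step 10.** The most likely failure is opening of the pyranone by nucleophilic attack at C2, which is most electrophilic while both phenols are capped, or sluggish C–Si cleavage. The fallback reverses the order of the last two operations; it sets out from 15 and returns at 17. Acid methanolysis of the acetals would first give 3-(2,2-dimethyl-2H-chromen-6-yl)-5,7-dihydroxy-6-(3-methylbut-2-en-1-yl)-2-(trimethylsilyl)-4H-chromen-4-one F8. Under the basic fluoride conditions (KF in methanol) the 7-phenoxide of F8 makes the pyranone electron-rich and resistant to ring opening, and desilylation would give 17.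

**Step 11.** The most likely failure is acid-catalysed addition of the 5- or 7-hydroxyl to the prenyl olefin (chroman formation), or hydration of the chromene, before the second acetal has gone. The fallback avoids protic acid; it sets out from 16 and returns at 17. Trimethylsilyl triflate with 2,2'-bipyridyl in CH2Cl2 at 0 °C would transfer the methoxymethyl groups to the bipyridyl and give 3-(2,2-dimethyl-2H-chromen-6-yl)-6-(3-methylbut-2-en-1-yl)-5,7-bis[(trimethylsilyl)oxy]-4H-chromen-4-one F9. Water at neutral pH would hydrolyse F9 to 17.

## Further compounds

F1 | step 9 | 2-(1-hydroxyethyl)-3,5-bis(methoxymethoxy)-4-(3-methylbut-2-en-1-yl)phenol (racemic) | CC(O)c1c(O)cc(OCOC)c(CC=C(C)C)c1OCOC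
F2 | step 9 | 1-[6-hydroxy-2,4-bis(methoxymethoxy)-3-(3-methylbut-2-en-1-yl)phenyl]ethan-1-one | CC(=O)c1c(O)cc(OCOC)c(CC=C(C)C)c1OCOC
F3 | step 9 | (2E)-3-(dimethylamino)-1-[6-hydroxy-2,4-bis(methoxymethoxy)-3-(3-methylbut-2-en-1-yl)phenyl]prop-2-en-1-one | CN(C)/C=C/C(=O)c1c(O)cc(OCOC)c(CC=C(C)C)c1OCOC
F4 | step 9 | 3-iodo-5,7-bis(methoxymethoxy)-6-(3-methylbut-2-en-1-yl)-4H-chromen-4-one | COCOc1cc2occ(I)c(=O)c2c(OCOC)c1CC=C(C)C
F5 | step 9 | 2-(2,2-dimethyl-2H-chromen-6-yl)-4,4,5,5-tetramethyl-1,3,2-dioxaborolane | CC1(C)C=Cc2cc(B3OC(C)(C)C(C)(C)O3)ccc2O1
F6 | step 3 | [3,5-bis(methoxymethoxy)-4-(prop-2-en-1-yl)phenoxy]tri(propan-2-yl)silane | C=CCc1c(OCOC)cc(O[Si](C(C)C)(C(C)C)C(C)C)cc1OCOC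
F7 | step 5 | 2-bromo-3,5-bis(methoxymethoxy)-4-(3-methylbut-2-en-1-yl)phenol | COCOc1cc(O)c(Br)c(OCOC)c1CC=C(C)C
F8 | step 10 | 3-(2,2-dimethyl-2H-chromen-6-yl)-5,7-dihydroxy-6-(3-methylbut-2-en-1-yl)-2-(trimethylsilyl)-4H-chromen-4-one | CC(C)=CCc1c(O)cc2oc([Si](C)(C)C)c(-c3ccc4c(c3)C=CC(C)(C)O4)c(=O)c2c1O
F9 | step 11 | 3-(2,2-dimethyl-2H-chromen-6-yl)-6-(3-methylbut-2-en-1-yl)-5,7-bis[(trimethylsilyl)oxy]-4H-chromen-4-one | CC(C)=CCc1c(O[Si](C)(C)C)cc2occ(-c3ccc4c(c3)C=CC(C)(C)O4)c(=O)c2c1O[Si](C)(C)C
A1 | alternative 1 | 6-allyl-3-(2,2-dimethyl-2H-chromen-6-yl)-5,7-bis(methoxymethoxy)-4H-chromen-4-one | C=CCc1c(OCOC)cc2occ(-c3ccc4c(c3)C=CC(C)(C)O4)c(=O)c2c1OCOC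
A2 | alternative 1 | {[5-allyl-4,6-bis(methoxymethoxy)-1-benzofuran-3-yl]oxy}(tert-butyl)dimethylsilane | C=CCc1c(OCOC)cc2occ(O[Si](C)(C)C(C)(C)C)c2c1OCOC
A3 | alternative 1 | 3-chloro-3-(2,2-dimethyl-2H-chromen-6-yl)-3H-diazirine | CC1(C)C=Cc2cc(C3(Cl)N=N3)ccc2O1
A4 | alternative 2 | 7-O-methoxymethyl isochandalone, 3-(2,2-dimethyl-2H-chromen-6-yl)-5-hydroxy-7-(methoxymethoxy)-6-(3-methylbut-2-en-1-yl)-4H-chromen-4-one | CC(C)=CCc1c(OCOC)cc2occ(-c3ccc4c(c3)C=CC(C)(C)O4)c(=O)c2c1O
A5 | alternative 2 | 7-O-methoxymethyl lupalbigenin, 5-hydroxy-3-[4-hydroxy-3-(3-methylbut-2-en-1-yl)phenyl]-7-(methoxymethoxy)-6-(3-methylbut-2-en-1-yl)-4H-chromen-4-one | COCOc1cc2occ(-c3ccc(O)c(CC=C(C)C)c3)c(=O)c2c(O)c1CC=C(C)C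
A6 | alternative 3 | 5,7-bis-O-methoxymethyl isochandalone (identical with 16) | COCOc1cc2occ(-c3ccc4c(c3)C=CC(C)(C)O4)c(=O)c2c(OCOC)c1CC=C(C)C
A7 | alternative 3 | 5,7-bis(methoxymethoxy)-3-{4-[(2-methylbut-3-yn-2-yl)oxy]phenyl}-6-(3-methylbut-2-en-1-yl)-4H-chromen-4-one | COCOc1cc2occ(-c3ccc(OC(C)(C)C#C)cc3)c(=O)c2c(OCOC)c1CC=C(C)C
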